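**Plan**

1. Locants: butenolide ring O1–C2(=O)–C3(CH3)=C4(OH)–C5, then exocyclic C6H and the chain C7(CH3)–C8–C9–C10–C11(CH3)–C12=C13–C14=C15(CH3)–C16–C17–C18–(3-furyl).
2. Cuts: O1–C5 and C3=C4 together (last forward step). Then C5–C6 (diazoacetate aldol), C13–C14 (Suzuki–Miyaura), C12=C13 (boron–Wittig), C15–C16 (carbocupration of propyne), C18–furan (oxetane opening), and the two C–CH3 bonds at C7 and C11 (double alkylation).
3. Enabling feature: C5 of the butenolide ring is both an enol-ester carbon and the α-carbon of carboxyl carbon C4, and its ring oxygen O1 is 1,2-related to exocyclic C6. A propanoate parked on C6 of an α-diazo ester (a temporary O–C6 bond) can therefore move to a carbene at C5, which creates O1–C5 and C5=C6. Its own α-carbon C3 then lies within five-ring reach of ester carbon C4.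
4. Forward order: two-directional build-up of the C2-symmetric C6–C12 diol, monoprotection, diene assembly with the furan fragment, aldehyde at C6, diazoacetate addition, propanoylation. The butenolide, the only ring that is made, closes last.
5. Stereochemistry: C7 and C11 (both R) come from one double Evans methylation. 12E comes from the boron–Wittig step and 14Z from syn-carbocupration, and both are kept by a stereoretentive coupling. The 5E alkene comes from the key step, which funnels both C6 epimers into one geometry.

Key step: step 15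

Remark on the structure: the bond symbols are read as 5E (C7 cis to C4, trans to O1), 12E, 14Z, 7R and 11R. In IUPAC side-chain locants these are 7E, 9Z, 2R and 6R. The compound is made as the drawn 4-hydroxy tautomer.

**Route**

Step 1
Reactants: 1 heptanedioyl dichloride; 2 (R)-4-benzyl-1,3-oxazolidin-2-one (2 equiv)
Product: 3 1,7-bis[(4R)-4-benzyl-2-oxo-1,3-oxazolidin-3-yl]heptane-1,7-dione
Conditions: Et3N, DMAP (cat.), CH2Cl2, 0 °C to rt
Reagents that add atoms: none
Why: DMAP-catalysed N-acylation of an oxazolidinone by an acid chloride is a standard imide synthesis, and it puts the same auxiliary on both ends so that the chain stays C2-symmetric.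

Step 2
Reactants: 3
Product: 5 (2R,6R)-1,7-bis[(4R)-4-benzyl-2-oxo-1,3-oxazolidin-3-yl]-2,6-dimethylheptane-1,7-dione, via disodium bis-enolate 4 (not isolated)
Conditions: NaN(SiMe3)2 (2.3 equiv), THF, −78 °C; MeI (excess), −78 to −30 °C
Reagents that add atoms: iodomethane, CI
Why: In this double Evans asymmetric alkylation each chelated Z-enolate is shielded on one face by the C4 benzyl group, so iodomethane enters from the other face and the (R)-auxiliary sets R at both new centres, while any facial error is diverted into a separable (2R,6S) diastereomer (statistical amplification of enantiopurity).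

Step 3
Reactants: 5
Product: 6 (2R,6R)-2,6-dimethylheptane-1,7-diol
Conditions: LiBH4, H2O (2 equiv), Et2O, 0 °C; aq NaOH work-up
Reagents that add atoms: none
Why: Reductive cleavage of N-acyloxazolidinones by LiBH4 proceeds by hydride attack at the exocyclic carbonyl, leaves the α-centres untouched and returns the auxiliary.

Step 4
Reactants: 6
Product: 8 (2R,6R)-7-[(tert-butyldimethylsilyl)oxy]-2,6-dimethylheptan-1-ol, via monosodium alkoxide 7 (not isolated)
Conditions: NaH (1.0 equiv), THF, rt; TBSCl (1.0 equiv)
Reagents that add atoms: tert-butyldimethylsilyl chloride, CC(C)(C)[Si](C)(C)Cl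
Why: Silylation through the sparingly soluble monosodium alkoxide favours single protection, and because the two hydroxyl groups of the C2-symmetric diol are homotopic either one gives the same compound.

Step 5
Reactants: 8
Product: 9 (2R,6R)-7-[(tert-butyldimethylsilyl)oxy]-2,6-dimethylheptanal
Conditions: TEMPO (cat.), PhI(OAc)2, CH2Cl2, rt
Reagents that add atoms: none
Why: Oxoammonium (TEMPO) oxidation stops at the aldehyde under nearly neutral conditions, so the α-methyl centre should not epimerise and the silyl ether is kept.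

Step 6
Reactants: 9; 10 bis(4,4,5,5-tetramethyl-1,3,2-dioxaborolan-2-yl)methane
Product: 12 tert-butyl{[(2R,6R,7E)-2,6-dimethyl-8-(4,4,5,5-tetramethyl-1,3,2-dioxaborolan-2-yl)oct-7-en-1-yl]oxy}dimethylsilane, via lithiated diborylmethane 11 (not isolated)
Conditions: lithium 2,2,6,6-tetramethylpiperidide, THF, 0 °C; then 9, −78 °C to rt
Reagents that add atoms: none
Why: In the boron–Wittig olefination the stabilised α-boryl carbanion adds to the aldehyde and syn B–O elimination from the less crowded adduct gives the E-alkenylboronate, and the weakly basic anion at low temperature spares the α-centre.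

Step 7
Reactants: 13 3-bromofuran; 14 oxetane
Product: 16 3-(furan-3-yl)propan-1-ol, via 3-furyllithium 15 (not isolated)
Conditions: n-BuLi, THF, −78 °C; then 14, BF3·OEt2, −78 °C
Reagents that add atoms: none
Why: Bromine–lithium exchange at −78 °C gives 3-furyllithium, which is kept cold to prevent drift to the 2-lithio isomer and opens the BF3-activated oxetane by SN2 attack driven by ring strain.

Step 8
Reactants: 16
Product: 17 3-(3-bromopropyl)furan
Conditions: CBr4, PPh3, CH2Cl2, 0 °C
Reagents that add atoms: carbon tetrabromide, BrC(Br)(Br)Br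
Why: The Appel reaction converts a primary alcohol into the bromide under neutral conditions that the acid-sensitive furan tolerates.

Step 9
Reactants: 17; 18 propyne
Product: 22 3-[(4Z)-5-iodo-4-methylpent-4-en-1-yl]furan, via Grignard reagent 19 (not isolated), via alkylcopper 20 (not isolated), via Z-alkenylcopper 21 (not isolated)
Conditions: Mg, Et2O; CuBr·SMe2, Et2O/Me2S, −45 °C; 18, −25 °C; I2, THF, −60 to 0 °C
Reagents that add atoms: iodine, II
Why: In the carbocupration of a terminal alkyne the alkylcopper adds syn across propyne with copper on the terminal carbon, so chain and copper are cis, and iodinolysis with retention gives the Z-iodide that carries the 14Z geometry.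

Step 10
Reactants: 12; 22
Product: 23 tert-butyl{[(2R,6R,7E,9Z)-13-(furan-3-yl)-2,6,10-trimethyltrideca-7,9-dien-1-yl]oxy}dimethylsilane
Conditions: Pd(dppf)Cl2 (5 mol %), aq K3PO4, THF, rt
Reagents that add atoms: none
Why: In the Suzuki–Miyaura coupling, oxidative addition of zerovalent palladium into the C–I bond, transmetalation and reductive elimination all go with retention, so both alkene geometries pass unchanged into the E,Z-diene.

Step 11
Reactants: 23
Product: 24 (2R,6R,7E,9Z)-13-(furan-3-yl)-2,6,10-trimethyltrideca-7,9-dien-1-ol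
Conditions: Bu4NF, THF, 0 °C to rt
Reagents that add atoms: none
Why: Fluoride-driven desilylation is selective for the Si–O bond and affects neither the furan nor the diene.

Step 12
Reactants: 24
Product: 25 (2R,6R,7E,9Z)-13-(furan-3-yl)-2,6,10-trimethyltrideca-7,9-dienal
Conditions: Dess–Martin periodinane, pyridine, CH2Cl2, 0 °C
Reagents that add atoms: none
Why: Buffered Dess–Martin oxidation gives the aldehyde quickly under mild conditions that are compatible with the furan, the diene and the epimerisable α-centre, and 25 is used at once.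

Step 13
Reactants: 25; 26 ethyl diazoacetate
Product: 28 ethyl (4R,8R,9E,11Z)-2-diazo-15-(furan-3-yl)-3-hydroxy-4,8,12-trimethylpentadeca-9,11-dienoate (both C3 epimers), via ethyl lithiodiazoacetate 27 (not isolated)
Conditions: LiN(iPr)2, 26, THF, −78 °C; then 25, −78 °C; AcOH quench at −78 °C
Reagents that add atoms: none
Why: The aldol-type addition of lithiated ethyl diazoacetate to aldehydes is fast at −78 °C, the cold acidic quench prevents retro-addition, and the new carbinol centre (C6) may form as an epimer mixture because step 15 erases it.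

Step 14
Reactants: 28; 29 propanoic anhydride
Product: 30 ethyl (4R,8R,9E,11Z)-2-diazo-15-(furan-3-yl)-4,8,12-trimethyl-3-(propanoyloxy)pentadeca-9,11-dienoate (both C3 epimers)
Conditions: Et3N, DMAP (cat.), CH2Cl2, 0 °C
Reagents that add atoms: none
Why: DMAP-catalysed esterification of the secondary alcohol leaves the acceptor-stabilised diazo group intact and installs O1, C2, C3 and the C3 methyl group through the temporary O–C6 bond.

Step 15
Reactants: 30
Product: 32 (5E)-5-[(2R,6R,7E,9Z)-13-(furan-3-yl)-2,6,10-trimethyltrideca-7,9-dien-1-ylidene]-4-hydroxy-3-methylfuran-2(5H)-one (target), via E-enol propanoate 31 (not isolated)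
Conditions: Rh2(O2CCPh3)4 (1 mol %), toluene (dilute), −40 to 0 °C, dark; then THF, LiN(SiMe3)2 (2.2 equiv), −78 to −30 °C; cold 0.5 M HCl
Reagents that add atoms: none
Why: Rh2(O2CCPh3)4 takes N2 from 30 and leaves an electrophilic rhodium carbene at C5, the carbonyl oxygen of the propanoate on C6 adds to it (five-membered 1,3-dioxolan-2-ylium ring), and collapse with rupture of the old C6–O bond and release of rhodium moves the acyloxy group to C5, which makes O1–C5 and C5=C6 and gives 31. LiN(SiMe3)2 added to the same flask then deprotonates the propanoate CH2 (C3), and the ester enolate attacks ethyl ester carbon C4 in a 5-exo-trig Dieckmann closure of the butenolide ring (C3–C4), after which ethoxide leaves and the product rests as its lithium tetronate until the acid quench. The closest known reaction types are the dirhodium-catalysed 1,2-acyloxy migration of β-acyloxy-α-diazo esters to 2-acyloxy-2-enoates and the Dieckmann condensation of 2-(acyloxy)acrylates to 5-ylidenetetronic acids with retention of alkene geometry. No stereocentre is created, and the alkene geometry is set in the migration: the C6–O bond must stand parallel to the empty carbene orbital, so the two other C6 substituents fall one beside the ester and one beside the rhodium paddlewheel, and the chain (C7) should avoid the triphenylacetate wall, lie next to C4 and end up cis to C4 and trans to O1 (5E), which is the bias that gives cis-enoates in 1,2-hydride shifts of such carbenes, and either C6 epimer reaches this arrangement by using the opposite carbene face, so the epimer mixture converges. The step needs acyloxy rather than hydride migration (helped by the electron-poor C6–H, the bulky carboxylate ligands and the low temperature, all of which retard the hydride shift), a 1,2-shift faster than carbene attack on the furan or diene (secured by proximity and dilution), and deprotonation at C3 rather than at C7–H (allylic strain in the E-alkene holds C7–H in the alkene plane, out of alignment with the π system, so the 7R centre is kept).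

**Compound list**

1 | heptanedioyl dichloride | O=C(Cl)CCCCCC(=O)Cl | starting material
2 | (R)-4-benzyl-1,3-oxazolidin-2-one | O=C1OC[C@@H](Cc2ccccc2)N1 | starting material
3 | 1,7-bis[(4R)-4-benzyl-2-oxo-1,3-oxazolidin-3-yl]heptane-1,7-dione | O=C(CCCCCC(=O)N1[C@H](Cc2ccccc2)COC1=O)N1[C@H](Cc2ccccc2)COC1=O | intermediate
4 | disodium bis-Z-enolate of 3 | [Na+].[Na+].[O-]/C(=C\CCC/C=C(\[O-])N1[C@H](Cc2ccccc2)COC1=O)N1[C@H](Cc2ccccc2)COC1=O | intermediate
5 | (2R,6R)-1,7-bis[(4R)-4-benzyl-2-oxo-1,3-oxazolidin-3-yl]-2,6-dimethylheptane-1,7-dione | O=C([C@H](C)CCC[C@@H](C)C(=O)N1[C@H](Cc2ccccc2)COC1=O)N1[C@H](Cc2ccccc2)COC1=O | intermediate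
6 | (2R,6R)-2,6-dimethylheptane-1,7-diol | OC[C@H](C)CCC[C@@H](C)CO | intermediate
7 | monosodium alkoxide of 6 | [Na+].[O-]C[C@H](C)CCC[C@@H](C)CO | intermediate
8 | (2R,6R)-7-[(tert-butyldimethylsilyl)oxy]-2,6-dimethylheptan-1-ol | CC(C)(C)[Si](C)(C)OC[C@H](C)CCC[C@@H](C)CO | intermediate
9 | (2R,6R)-7-[(tert-butyldimethylsilyl)oxy]-2,6-dimethylheptanal | CC(C)(C)[Si](C)(C)OC[C@H](C)CCC[C@@H](C)C=O | intermediate
10 | bis(4,4,5,5-tetramethyl-1,3,2-dioxaborolan-2-yl)methane | C(B1OC(C)(C)C(C)(C)O1)B1OC(C)(C)C(C)(C)O1 | starting material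
11 | lithiobis(4,4,5,5-tetramethyl-1,3,2-dioxaborolan-2-yl)methane | [Li]C(B1OC(C)(C)C(C)(C)O1)B1OC(C)(C)C(C)(C)O1 | intermediate
12 | tert-butyl{[(2R,6R,7E)-2,6-dimethyl-8-(4,4,5,5-tetramethyl-1,3,2-dioxaborolan-2-yl)oct-7-en-1-yl]oxy}dimethylsilane | CC(C)(C)[Si](C)(C)OC[C@H](C)CCC[C@@H](C)/C=C/B1OC(C)(C)C(C)(C)O1 | intermediate
13 | 3-bromofuran | Brc1ccoc1 | starting material
14 | oxetane | C1COC1 | starting material
15 | 3-furyllithium | [Li]c1ccoc1 | intermediate
16 | 3-(furan-3-yl)propan-1-ol | OCCCc1ccoc1 | intermediate
17 | 3-(3-bromopropyl)furan | BrCCCc1ccoc1 | intermediate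
18 | propyne | CC#C | starting material
19 | [3-(furan-3-yl)propyl]magnesium bromide | Br[Mg]CCCc1ccoc1 | intermediate
20 | [3-(furan-3-yl)propyl]copper (MgBr2 complex, drawn without the salt) | [Cu]CCCc1ccoc1 | intermediate
21 | [(1Z)-5-(furan-3-yl)-2-methylpent-1-en-1-yl]copper (MgBr2 complex, drawn without the salt) | [Cu]/C=C(/C)CCCc1ccoc1 | intermediate
22 | 3-[(4Z)-5-iodo-4-methylpent-4-en-1-yl]furan | I/C=C(/C)CCCc1ccoc1 | intermediate
23 | tert-butyl{[(2R,6R,7E,9Z)-13-(furan-3-yl)-2,6,10-trimethyltrideca-7,9-dien-1-yl]oxy}dimethylsilane | CC(C)(C)[Si](C)(C)OC[C@H](C)CCC[C@@H](C)/C=C/C=C(/C)CCCc1ccoc1 | intermediate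
24 | (2R,6R,7E,9Z)-13-(furan-3-yl)-2,6,10-trimethyltrideca-7,9-dien-1-ol | OC[C@H](C)CCC[C@@H](C)/C=C/C=C(/C)CCCc1ccoc1 | intermediate
25 | (2R,6R,7E,9Z)-13-(furan-3-yl)-2,6,10-trimethyltrideca-7,9-dienal | O=C[C@H](C)CCC[C@@H](C)/C=C/C=C(/C)CCCc1ccoc1 | intermediate
26 | ethyl diazoacetate | CCOC(=O)C=[N+]=[N-] | starting material
27 | ethyl lithiodiazoacetate | CCOC(=O)C([Li])=[N+]=[N-] | intermediate
28 | ethyl (4R,8R,9E,11Z)-2-diazo-15-(furan-3-yl)-3-hydroxy-4,8,12-trimethylpentadeca-9,11-dienoate (C3 epimers) | CCOC(=O)C(=[N+]=[N-])C(O)[C@H](C)CCC[C@@H](C)/C=C/C=C(/C)CCCc1ccoc1 | intermediate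
29 | propanoic anhydride | CCC(=O)OC(=O)CC | starting material
30 | ethyl (4R,8R,9E,11Z)-2-diazo-15-(furan-3-yl)-4,8,12-trimethyl-3-(propanoyloxy)pentadeca-9,11-dienoate (C3 epimers) | CCOC(=O)C(=[N+]=[N-])C(OC(=O)CC)[C@H](C)CCC[C@@H](C)/C=C/C=C(/C)CCCc1ccoc1 | intermediate
31 | ethyl (2E,4R,8R,9E,11Z)-15-(furan-3-yl)-4,8,12-trimethyl-2-(propanoyloxy)pentadeca-2,9,11-trienoate | CCOC(=O)/C(OC(=O)CC)=C\[C@H](C)CCC[C@@H](C)/C=C/C=C(/C)CCCc1ccoc1 | intermediate
32 | (5E)-5-[(2R,6R,7E,9Z)-13-(furan-3-yl)-2,6,10-trimethyltrideca-7,9-dien-1-ylidene]-4-hydroxy-3-methylfuran-2(5H)-one | CC1=C(O)/C(=C\[C@H](C)CCC[C@@H](C)/C=C/C=C(/C)CCCc2ccoc2)OC1=O | target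

**Step count**

Total step count: 15. Longest linear sequence: 12 (steps 1–6 and 10–15).

**Steps most likely to fail**

Step 15. Hydride migration from C6 may overtake acyloxy migration at the rhodium carbene. The preference for placing the chain beside the ester may also be too weak, which would erode the geometry at C5=C6.
The fallback sets out from aldehyde 25 and comes back at enol ester 31. Bis(2,2,2-trifluoroethyl) phosphite is added to ethyl glyoxylate (Pudovik reaction, Et3N cat.) to give ethyl 2-[bis(2,2,2-trifluoroethoxy)phosphoryl]-2-hydroxyacetate F1. Anhydride 29 with pyridine converts it into ethyl 2-[bis(2,2,2-trifluoroethoxy)phosphoryl]-2-(propanoyloxy)acetate F2. A Still–Gennari-type olefination of 25 with F2 (KN(SiMe3)2, 18-crown-6, THF, −78 °C) builds C5=C6 with the chain cis to the ester. This gives 31, now isolated, which is closed with LiN(SiMe3)2 as in the second stage of step 15.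

Step 9. Homocoupling during Grignard formation, thermal decay of the alkylcopper, or slow and poorly regioselective addition to propyne may starve the iodination.
The fallback sets out from bromide 17 (with propyne 18) and comes back at iodide 22. Zinc dust and LiCl in THF convert 17 into [3-(furan-3-yl)propyl]zinc bromide F3. Separately, syn-bromoboration of 18 with BBr3 gives dibromo[(1Z)-2-bromoprop-1-en-1-yl]borane F4. Pinacol turns this into 2-[(1Z)-2-bromoprop-1-en-1-yl]-4,4,5,5-tetramethyl-1,3,2-dioxaborolane F5. Negishi coupling of F3 at the C–Br bond of F5 (Pd(P(t-Bu)3)2 cat., THF) gives, with retention, 2-[(1Z)-5-(furan-3-yl)-2-methylpent-1-en-1-yl]-4,4,5,5-tetramethyl-1,3,2-dioxaborolane F6. NaOH followed by I2 replaces boron by iodine with retention to give 22.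

Step 7. Migration of lithium from C3 to C2 of the furan, or consumption of the organolithium by BF3 before ring opening, may cut the conversion.
The fallback sets out from 3-bromofuran 13 and comes back at alcohol 16. Commercial allyl tert-butyldimethylsilyl ether is hydroborated with 9-borabicyclo[3.3.1]nonane to give 9-{3-[(tert-butyldimethylsilyl)oxy]propyl}-9-borabicyclo[3.3.1]nonane F7. A B-alkyl Suzuki–Miyaura coupling with 13 (Pd(dppf)Cl2, K3PO4, DMF/THF, 50 °C) gives tert-butyl[3-(furan-3-yl)propoxy]dimethylsilane F8. Bu4NF then frees 16.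

**Further compounds**

F1 | step 15 | ethyl 2-[bis(2,2,2-trifluoroethoxy)phosphoryl]-2-hydroxyacetate | CCOC(=O)C(O)P(=O)(OCC(F)(F)F)OCC(F)(F)F
F2 | step 15 | ethyl 2-[bis(2,2,2-trifluoroethoxy)phosphoryl]-2-(propanoyloxy)acetate | CCOC(=O)C(OC(=O)CC)P(=O)(OCC(F)(F)F)OCC(F)(F)F
F3 | step 9 | [3-(furan-3-yl)propyl]zinc bromide | Br[Zn]CCCc1ccoc1
F4 | step 9 | dibromo[(1Z)-2-bromoprop-1-en-1-yl]borane | C/C(Br)=C/B(Br)Br
F5 | step 9 | 2-[(1Z)-2-bromoprop-1-en-1-yl]-4,4,5,5-tetramethyl-1,3,2-dioxaborolane | C/C(Br)=C/B1OC(C)(C)C(C)(C)O1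
F6 | step 9 | 2-[(1Z)-5-(furan-3-yl)-2-methylpent-1-en-1-yl]-4,4,5,5-tetramethyl-1,3,2-dioxaborolane | C/C(CCCc1ccoc1)=C/B1OC(C)(C)C(C)(C)O1
F7 | step 7 | 9-{3-[(tert-butyldimethylsilyl)oxy]propyl}-9-borabicyclo[3.3.1]nonane | CC(C)(C)[Si](C)(C)OCCCB1C2CCCC1CCC2
F8 | step 7 | tert-butyl[3-(furan-3-yl)propoxy]dimethylsilane | CC(C)(C)[Si](C)(C)OCCCc1ccoc1
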